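The synthesis builds ring D, the resorcinol ring C4a''–C8a'' of the 7-hydroxyflavone half, around the pre-existing biaryl bond, so that the crowded C3'–C8'' link is never made by coupling. The feature used is that C8'' holds the ring B aryl between the oxygens on C7'' and C8a'', with the C4'' acyl carbon on C4a''. A Diels–Alder reaction of a bis-silyloxy diene with but-3-yn-2-one forms C8a''–C4a'' and C6''–C5'' and, after loss of methanol and silyl groups, delivers the 3-aryl-2,4-dihydroxyacetophenone in one operation. The diene is the ketene silyl acetal–silyl enol ether of a 2-aryl acetoacetate whose 5-bromo-2-methoxyphenyl group later anchors the methoxyflavone half.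

Key step: step 5

Numbering: unprimed locants belong to the 7-methoxyflavone, primed locants to its 2-aryl ring (ring B), doubly primed locants to the 7-hydroxyflavone, whose benzo ring is ring D.

Assumption: the target is drawn without an axial descriptor, so the C3'–C8'' biaryl axis is treated as configurationally undefined and no step is asked to control it.

**Step 1**
Reactants: 1 (5-bromo-2-methoxyphenyl)acetic acid
Product: 2 methyl (5-bromo-2-methoxyphenyl)acetate
Conditions: MeOH, H2SO4 (cat.), reflux
Reagents that add atoms: methanol, CO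
Why: Fischer esterification of an unhindered arylacetic acid is driven to the ester by the large excess of methanol.

**Step 2**
Reactants: 2 methyl (5-bromo-2-methoxyphenyl)acetate
Product: 3 methyl 2-(5-bromo-2-methoxyphenyl)-3-oxobutanoate
Conditions: LiN(SiMe3)2 (2.2 equiv), THF, −78 °C; AcCl (1.2 equiv), −78 → 0 °C; aq NH4Cl
Reagents that add atoms: acetyl chloride, CC(Cl)=O
Why: Claisen-type C-acylation of the lithium ester enolate should succeed because the second equivalent of base converts the more acidic beta-keto ester into its enolate as it forms, which blocks a second acylation, while the aryl bromide is inert to the amide base at −78 °C.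

**Step 3**
Reactants: 3 methyl 2-(5-bromo-2-methoxyphenyl)-3-oxobutanoate
Product: 4 methyl 2-(5-bromo-2-methoxyphenyl)-3-(trimethylsilyloxy)but-2-enoate
Conditions: Me3SiCl (1.5 equiv), Et3N (1.6 equiv), PhMe, 20 °C, 48 h
Reagents that add atoms: chlorotrimethylsilane, C[Si](C)(C)Cl
Why: Silyl enol ether formation by soft enolisation works well on a 2-substituted beta-keto ester, which is largely enolised and is silylated on the ketone oxygen.

**Step 4**
Reactants: 4 methyl 2-(5-bromo-2-methoxyphenyl)-3-(trimethylsilyloxy)but-2-enoate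
Product: 5 [2-(5-bromo-2-methoxyphenyl)-1-methoxybuta-1,3-diene-1,3-diyl]bis(oxy)bis(trimethylsilane)
Conditions: LiN(iPr)2 (1.3 equiv), THF, −78 °C; Me3SiCl (1.5 equiv), −78 → 20 °C; filtered under argon and used crude
Reagents that add atoms: chlorotrimethylsilane, C[Si](C)(C)Cl
Why: Kinetic deprotonation of the allylic methyl group gives the ester dienolate, whose O-silylation is the standard preparation of 1-alkoxy-1,3-bis(silyloxy)butadienes, and the cold amide base should leave the aryl bromide untouched.

**Step 5**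
Reactants: 5 [2-(5-bromo-2-methoxyphenyl)-1-methoxybuta-1,3-diene-1,3-diyl]bis(oxy)bis(trimethylsilane); 6 but-3-yn-2-one
Product: 8 1-[3-(5-bromo-2-methoxyphenyl)-2,4-dihydroxyphenyl]ethanone, via silyl ketal cycloadduct 7 (not isolated)
Conditions: PhMe, 0 → 60 °C, sealed tube; then 1 M HCl, THF, 20 °C
Reagents that add atoms: none
Why: The electron-rich diene 5 and the electron-poor ynone 6 should combine in a normal-demand Diels–Alder reaction, concerted but strongly asynchronous or, at the stepwise limit, a Mukaiyama–Michael addition followed by closure of the allenolate carbon onto the silyloxy(methoxy)carbenium centre; the closest known reaction type is the cycloaddition of 1-alkoxy-1,3-bis(silyloxy)butadienes to acetylenic ketones and esters, which gives resorcinol derivatives. Ring D closes as the six-membered ring of a [4+2] cycloaddition, the diene reaching its s-cis form because the C2 aryl group can twist out of the diene plane. The only stereocentre formed, the silyl methyl ketal carbon of 7, is racemic and disappears when acid removes the silyl groups, the ketal expels methanol and the dienone tautomerises to the phenol, so no stereocontrol is needed. The selectivity required is regiochemical: the unsubstituted CH2 terminus, the most nucleophilic diene carbon, must bond to the beta carbon of the ynone and the ketene acetal carbon to the alpha carbon, which the matched polarisation of the two partners secures and which places the acetyl group on C4a'' next to C8a''. Because the aryl group arrives on the diene, the hindered C8'' position never has to take part in a cross-coupling.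

**Step 6**
Reactants: 8 1-[3-(5-bromo-2-methoxyphenyl)-2,4-dihydroxyphenyl]ethanone
Product: 9 1-[4-(benzyloxy)-3-(5-bromo-2-methoxyphenyl)-2-hydroxyphenyl]ethanone
Conditions: BnBr (1.05 equiv), K2CO3 (1.1 equiv), acetone, reflux
Reagents that add atoms: benzyl bromide, BrCc1ccccc1
Why: Williamson etherification should take place only at the 4-OH (O7''), because the 2-OH is tied up in a hydrogen bond to the acetyl carbonyl and is the less acidic and less nucleophilic site.

**Step 7**
Reactants: 9 1-[4-(benzyloxy)-3-(5-bromo-2-methoxyphenyl)-2-hydroxyphenyl]ethanone; 10 4-(benzyloxy)benzaldehyde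
Product: 11 (E)-1-[4-(benzyloxy)-3-(5-bromo-2-methoxyphenyl)-2-hydroxyphenyl]-3-[4-(benzyloxy)phenyl]prop-2-en-1-one
Conditions: KOH (50% aq), EtOH, 20 °C; then dilute HCl
Reagents that add atoms: none
Why: Claisen–Schmidt condensation of the acetophenone enolate with a non-enolisable aldehyde, followed by E1cB dehydration, should give the conjugated chalcone as the thermodynamically preferred E isomer.

**Step 8**
Reactants: 11 (E)-1-[4-(benzyloxy)-3-(5-bromo-2-methoxyphenyl)-2-hydroxyphenyl]-3-[4-(benzyloxy)phenyl]prop-2-en-1-one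
Product: 12 7-(benzyloxy)-2-[4-(benzyloxy)phenyl]-8-(5-bromo-2-methoxyphenyl)-4H-chromen-4-one
Conditions: I2 (10 mol%), DMSO, 130 °C
Reagents that add atoms: none
Why: Iodine-catalysed oxidative cyclisation of a 2'-hydroxychalcone (oxa-Michael closure, alpha-iodination and loss of HI, which DMSO reoxidises) is a standard flavone synthesis that benzyl ethers and aryl bromides tolerate.

**Step 9**
Reactants: 12 7-(benzyloxy)-2-[4-(benzyloxy)phenyl]-8-(5-bromo-2-methoxyphenyl)-4H-chromen-4-one; 13 ethynyl(trimethyl)silane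
Product: 15 7-(benzyloxy)-2-[4-(benzyloxy)phenyl]-8-(5-ethynyl-2-methoxyphenyl)-4H-chromen-4-one, via silylalkyne 14 (not isolated)
Conditions: PdCl2(PPh3)2 (5 mol%), CuI (10 mol%), Et3N/DMF, 80 °C, sealed tube; then K2CO3 (cat.), MeOH/THF, 20 °C
Reagents that add atoms: none
Why: Sonogashira coupling of the aryl bromide with the silyl-capped alkyne prevents double arylation, and mild methanolysis of the C–Si bond then frees the terminal alkyne without harming the flavone.

**Step 10**
Reactants: 15 7-(benzyloxy)-2-[4-(benzyloxy)phenyl]-8-(5-ethynyl-2-methoxyphenyl)-4H-chromen-4-one; 16 2-iodo-5-methoxyphenol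
Product: 18 7-(benzyloxy)-2-[4-(benzyloxy)phenyl]-8-[2-methoxy-5-(7-methoxy-4-oxo-4H-chromen-2-yl)phenyl]-4H-chromen-4-one, via hydroxyaryl ynone 17 (not isolated)
Conditions: PdCl2(dppf) (5 mol%), CO (20 bar), Et2NH, 120 °C
Reagents that add atoms: carbon monoxide, [C-]#[O+]
Why: Carbonylative Sonogashira annulation (oxidative addition of the aryl iodide to zerovalent palladium, CO insertion, acyl–alkynyl coupling) gives the ynone, and in diethylamine this closes through the enaminone in the 6-endo sense to the flavone and not to the aurone.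

**Step 11**
Reactants: 18 7-(benzyloxy)-2-[4-(benzyloxy)phenyl]-8-[2-methoxy-5-(7-methoxy-4-oxo-4H-chromen-2-yl)phenyl]-4H-chromen-4-one
Product: 19 7-hydroxy-2-(4-hydroxyphenyl)-8-[2-methoxy-5-(7-methoxy-4-oxo-4H-chromen-2-yl)phenyl]-4H-chromen-4-one
Conditions: H2 (1 atm), 10% Pd/C, THF/MeOH, 20 °C, stopped at full debenzylation
Reagents that add atoms: none
Why: Catalytic hydrogenolysis cleaves both aryl benzyl ethers under conditions that leave aryl methyl ethers alone and, with monitoring, the pyranone double bonds intact.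

**Compound list**

1 | (5-bromo-2-methoxyphenyl)acetic acid | COc1ccc(Br)cc1CC(=O)O | starting material
2 | methyl (5-bromo-2-methoxyphenyl)acetate | COC(=O)Cc1cc(Br)ccc1OC | intermediate
3 | methyl 2-(5-bromo-2-methoxyphenyl)-3-oxobutanoate (racemic, enolisable) | COC(=O)C(C(C)=O)c1cc(Br)ccc1OC | intermediate
4 | methyl 2-(5-bromo-2-methoxyphenyl)-3-(trimethylsilyloxy)but-2-enoate (double-bond geometry not defined) | COC(=O)C(c1cc(Br)ccc1OC)=C(C)O[Si](C)(C)C | intermediate
5 | [2-(5-bromo-2-methoxyphenyl)-1-methoxybuta-1,3-diene-1,3-diyl]bis(oxy)bis(trimethylsilane) (geometry at C1=C2 not defined) | COC(O[Si](C)(C)C)=C(c1cc(Br)ccc1OC)C(=C)O[Si](C)(C)C | intermediate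
6 | but-3-yn-2-one | CC(=O)C#C | starting material
7 | 1-[5-(5-bromo-2-methoxyphenyl)-6-methoxy-4,6-bis(trimethylsilyloxy)cyclohexa-1,4-dien-1-yl]ethanone (racemic) | COC1(O[Si](C)(C)C)C(C(C)=O)=CCC(O[Si](C)(C)C)=C1c1cc(Br)ccc1OC | intermediate
8 | 1-[3-(5-bromo-2-methoxyphenyl)-2,4-dihydroxyphenyl]ethanone | CC(=O)c1ccc(O)c(-c2cc(Br)ccc2OC)c1O | intermediate
9 | 1-[4-(benzyloxy)-3-(5-bromo-2-methoxyphenyl)-2-hydroxyphenyl]ethanone | CC(=O)c1ccc(OCc2ccccc2)c(-c2cc(Br)ccc2OC)c1O | intermediate
10 | 4-(benzyloxy)benzaldehyde | O=Cc1ccc(OCc2ccccc2)cc1 | starting material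
11 | (E)-1-[4-(benzyloxy)-3-(5-bromo-2-methoxyphenyl)-2-hydroxyphenyl]-3-[4-(benzyloxy)phenyl]prop-2-en-1-one | O=C(/C=C/c1ccc(OCc2ccccc2)cc1)c1ccc(OCc2ccccc2)c(-c2cc(Br)ccc2OC)c1O | intermediate
12 | 7-(benzyloxy)-2-[4-(benzyloxy)phenyl]-8-(5-bromo-2-methoxyphenyl)-4H-chromen-4-one | COc1ccc(Br)cc1-c1c(OCc2ccccc2)ccc2c(=O)cc(-c3ccc(OCc4ccccc4)cc3)oc12 | intermediate
13 | ethynyl(trimethyl)silane | C#C[Si](C)(C)C | starting material
14 | 7-(benzyloxy)-2-[4-(benzyloxy)phenyl]-8-{2-methoxy-5-[(trimethylsilyl)ethynyl]phenyl}-4H-chromen-4-one | COc1ccc(C#C[Si](C)(C)C)cc1-c1c(OCc2ccccc2)ccc2c(=O)cc(-c3ccc(OCc4ccccc4)cc3)oc12 | intermediate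
15 | 7-(benzyloxy)-2-[4-(benzyloxy)phenyl]-8-(5-ethynyl-2-methoxyphenyl)-4H-chromen-4-one | COc1ccc(C#C)cc1-c1c(OCc2ccccc2)ccc2c(=O)cc(-c3ccc(OCc4ccccc4)cc3)oc12 | intermediate
16 | 2-iodo-5-methoxyphenol | COc1ccc(I)c(O)c1 | starting material
17 | 7-(benzyloxy)-2-[4-(benzyloxy)phenyl]-8-{5-[3-(2-hydroxy-4-methoxyphenyl)-3-oxoprop-1-yn-1-yl]-2-methoxyphenyl}-4H-chromen-4-one | COc1ccc(C(=O)C#Cc2ccc(OC)c(c2)-c2c(OCc3ccccc3)ccc3c(=O)cc(-c4ccc(OCc5ccccc5)cc4)oc23)c(O)c1 | intermediate
18 | 7-(benzyloxy)-2-[4-(benzyloxy)phenyl]-8-[2-methoxy-5-(7-methoxy-4-oxo-4H-chromen-2-yl)phenyl]-4H-chromen-4-one | COc1ccc2c(=O)cc(-c3ccc(OC)c(-c4c(OCc5ccccc5)ccc5c(=O)cc(-c6ccc(OCc7ccccc7)cc6)oc45)c3)oc2c1 | intermediate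
19 | 7-hydroxy-2-(4-hydroxyphenyl)-8-[2-methoxy-5-(7-methoxy-4-oxo-4H-chromen-2-yl)phenyl]-4H-chromen-4-one (CNP0121664.0) | COc1ccc2c(=O)cc(-c3ccc(OC)c(-c4c(O)ccc5c(=O)cc(-c6ccc(O)cc6)oc45)c3)oc2c1 | target

**Step count and risks**

Total step count: 11. Longest linear sequence: 11 steps (1 → 19); compounds 6, 10, 13 and 16 are bought.

Steps most likely to fail:

1. Step 5. The diene, hindered by its ortho-methoxyaryl group at C2, may add too slowly, so that the ynone oligomerises and the diene is lost to protodesilylation before ring D closes. The fallback makes the biaryl bond by Suzuki–Miyaura coupling; it sets out from 10 and comes back to the route at 12. Commercial 1-(2,4-dihydroxyphenyl)ethanone is iodinated at C3, between the two hydroxyl groups (I2, HIO3, aq EtOH), to 1-(2,4-dihydroxy-3-iodophenyl)ethanone F1. This is benzylated at the free 4-OH (BnBr, K2CO3, acetone) to 1-[4-(benzyloxy)-2-hydroxy-3-iodophenyl]ethanone F2, and condensed with 10 (KOH, EtOH) to (E)-1-[4-(benzyloxy)-2-hydroxy-3-iodophenyl]-3-[4-(benzyloxy)phenyl]prop-2-en-1-one F3. Cyclisation (I2 cat., DMSO, 130 °C) gives 7-(benzyloxy)-2-[4-(benzyloxy)phenyl]-8-iodo-4H-chromen-4-one F4. Coupling with commercial (5-bromo-2-methoxyphenyl)boronic acid (Pd(PPh3)4, Na2CO3, DME/H2O, 80 °C), in which the iodide should react ahead of the bromide, then gives 12.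

2. Step 10. Direct coupling of alkyne and iodophenol without CO uptake (leading to a 2-arylbenzofuran) or 5-exo closure of the ynone may outrun the carbonylative 6-endo pathway. The fallback attaches a ready-made chromone instead of building the pyranone; it sets out from 12 and comes back at 18. Bromide 12 is borylated with tetrahydroxydiboron (Pd(OAc)2, XPhos, KOAc, EtOH/THF, 80 °C) to {3-[7-(benzyloxy)-2-[4-(benzyloxy)phenyl]-4-oxo-4H-chromen-8-yl]-4-methoxyphenyl}boronic acid F5. Conjugate addition of F5 to commercial 7-methoxy-4H-chromen-4-one, catalysed by divalent palladium (Pd(OCOCF3)2, 2,2'-bipyridine, NH4PF6, H2O, ClCH2CH2Cl, 60 °C), gives the racemic flavanone 7-(benzyloxy)-2-[4-(benzyloxy)phenyl]-8-[2-methoxy-5-(7-methoxy-4-oxochroman-2-yl)phenyl]-4H-chromen-4-one F6. Dehydrogenation (I2 cat., DMSO, 130 °C) then gives 18.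

3. Step 4. Incomplete deprotonation of the methyl group, C-silylation or loss of the first silyl group on handling may leave a diene too impure for the cycloaddition. The fallback replaces the lithium dienolate by soft enolisation; it sets out from 3 and comes back at 5. Treatment of 3 with Me3SiOTf (2.2 equiv) and Et3N (2.5 equiv) in Et2O at 0 → 20 °C should silylate twice in one flask, passing through 4 without isolation and avoiding any strong base; no new compound is made.

**Further compounds**

F1 | step 5 | 1-(2,4-dihydroxy-3-iodophenyl)ethanone | CC(=O)c1ccc(O)c(I)c1O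
F2 | step 5 | 1-[4-(benzyloxy)-2-hydroxy-3-iodophenyl]ethanone | CC(=O)c1ccc(OCc2ccccc2)c(I)c1O
F3 | step 5 | (E)-1-[4-(benzyloxy)-2-hydroxy-3-iodophenyl]-3-[4-(benzyloxy)phenyl]prop-2-en-1-one | O=C(/C=C/c1ccc(OCc2ccccc2)cc1)c1ccc(OCc2ccccc2)c(I)c1O
F4 | step 5 | 7-(benzyloxy)-2-[4-(benzyloxy)phenyl]-8-iodo-4H-chromen-4-one | O=c1cc(-c2ccc(OCc3ccccc3)cc2)oc2c(I)c(OCc3ccccc3)ccc12
F5 | step 10 | {3-[7-(benzyloxy)-2-[4-(benzyloxy)phenyl]-4-oxo-4H-chromen-8-yl]-4-methoxyphenyl}boronic acid | COc1ccc(B(O)O)cc1-c1c(OCc2ccccc2)ccc2c(=O)cc(-c3ccc(OCc4ccccc4)cc3)oc12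
F6 | step 10 | 7-(benzyloxy)-2-[4-(benzyloxy)phenyl]-8-[2-methoxy-5-(7-methoxy-4-oxochroman-2-yl)phenyl]-4H-chromen-4-one (racemic at the flavanone C2) | COc1ccc2c(c1)OC(CC2=O)c1ccc(OC)c(c1)-c1c(OCc2ccccc2)ccc2c(=O)cc(-c3ccc(OCc4ccccc4)cc3)oc12
F0 | step 4 | none | none
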